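I began with the easy step, starting material closing to ring, whose rate goes with the first power of one concentration, that of free starting material.

| setting | birch | cedar | larch |
|---|---|---|---|
| starting material | 3.0 M | 3.0 M | 3.0 M |
| time | 30 h |  | 30 h |
| remark | plug flow through a tube for 30 h, no back-mixing | a single well-mixed tank run continuously and read at steady state, 30 h in it on average | a closed flask charged with all of it at once and left for 30 h |

    starting material + starting material ⇌ open dimer (K1 = 0.0629 /M, k1 = 0.692 /M/h)
    starting material → ring (k2 = 0.280 /h)
    starting material + ring ⇌ idle adduct, settled at all times (K3 = 0.16 /M)
    ring → over-reaction product (k4 = 0.0238 /h)
    ring ⇌ isomer of the product (K5 = 2.5, k5 = 0.00938 /h)

- in percentages every species weighs as the starting material in it: one open dimer or idle adduct counts as two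
- for ring the idle adduct is counted in
- for a step with 2 of a species take k times the square, and two of it per event
- the stated concentrations are those of everything mixed, before any reaction; amounts are the same in each set-up
- in an amount of ring, one idle adduct counts as one ring
- run time (birch): 30 h

1. the set-up with the highest amount of ring at the outlet or at the end, in percent of the starting material put in ("none" if the first two lie within 2 percentage points) (birch / cedar / larch / none)
2. amount of ring at the outlet or at the end, in percent of the starting material put in, birch
3. amount of ring at the outlet or at the end, in percent of the starting material put in, cedar
4. amount of ring at the outlet or at the end, in percent of the starting material put in, larch

With that step by itself the half-life of starting material is 2.5 h, far shorter than the 30 h available, so for birch and larch, which follow the same history in a tube and in a closed flask, my count turned >99.9 % of it into ring. In cedar, the tank, reaction must balance outflow at the outlet concentration, so the share converted is the rate constant times the mean time, divided by one plus that product: 89.4 %, leaving 0.319 M.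

Adding the open dimer and the idle adduct changed little in my cedar count, since their constants times that concentration came to 0.0201 and 0.0511, both far below one. At the start of birch the same products are 0.19 and 0.48, an early hold-up that I left uncounted.

Then I added what takes ring away, and with it the quantity I carried: the ring's loss constant, the sum of the forward constants of its passing into over-reaction product and into isomer of the product, 0.0332 /h. Multiplied by the time it gives a loss number of 0.996. In the tank, converted material is divided by one plus that number, which gave 44.8 % for cedar. The usual formula for consecutive first-order steps gave 41.9 % for birch and 41.9 % for larch. That gap of 2.9 percentage points stood against a margin of 2 points, and with the way back from isomer of the product uncounted I left the call open.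

The forecast, higher than my figure for birch and larch, gave 45.5 %, 45.3 % and 45.5 % for birch, cedar and larch, and called none, holding that “these effects nearly cancel”.

The flask gave 45.3 % in birch, 45.3 % in cedar and 45.3 % in larch, so the call was none. Cedar's ring was half of the share I had taken as converted, with a loss number of 0.996. For a second cedar, with the passing of ring into isomer of the product struck out both ways, I took 0.00938 /h from the loss constant, leaving a loss number of 0.715 and a ring share of 52.1 %, and that run read 51.7 %.

The rate constants were set for the occasion; no experiment stands behind them.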